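**Plan**

- Locants are those of the bicyclic core and are also used for open precursors. Ring B: C1(H)=C8a, C2(=O), C3(=CMe2), C4(H2), C4a(Me). Ring A: C4a, C5(HMe), C6(H–O), C7=C8, C8a.
- Retrosynthesis: cut the ester C–O (alcohol 17 + acid 22), then C3=CMe2 (acetone aldol), then C4–C4a (opening ring B to trienone 11), then C2–C3 (vinyl Grignard) and C1=C8a (olefination). This leaves ring A enone 7, made from 2,3-dimethylcyclohex-2-en-1-one 1.
- Enabling feature: ring B is a cross-conjugated dienone. Its C2 carbonyl lies between C1=C8a and C3, and its C4 methylene joins the quaternary C4a, so ring B is the 6π closure product of the 3-oxidohexatriene C4a=C8a–C1=C2(O−)–C3=C4. The C7=C8 bond of ring A leaves C4a–H as the only γ-hydrogen of the open dienone.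
- Forward: ring A first (steps 1–5), chain attached at C8a (steps 6, 7), ring B closed at C4–C4a with in-flask aldol capture (step 8), then dehydration, desilylation and acylation with acid 22 (steps 9, 10, 14).
- Stereochemistry: C6 from oxazaborolidine reduction (step 1); C5 from hydrogenation anti to the silyl ether (step 4); C4a from ring closure anti to the C5 methyl (step 8); the side-chain centre from (S)-2-methylbutan-1-ol 18.

Key step: step 8

Remark: step 6 may give E/Z and C4a-epimeric mixtures and step 8 gives C3 epimers of 15. All of these converge (on trienolate 13 and on 16 respectively), so one isomer is drawn in each case.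

**Route**

Step 1
Reactants: 1 2,3-dimethylcyclohex-2-en-1-one
Product: 2 (1S)-2,3-dimethylcyclohex-2-en-1-ol
Conditions: (R)-2-methyl-CBS-oxazaborolidine (10 mol %), BH3·SMe2, THF, −20 °C; MeOH quench
Reagents that add atoms: none
Why: Corey–Bakshi–Shibata reduction: with the alkene carbon as the large group, the (R)-catalyst should deliver hydride to the face that gives the (1S)-carbinol, the future C6.

Step 2
Reactants: 2 (1S)-2,3-dimethylcyclohex-2-en-1-ol
Product: 3 tert-butyl{[(1S)-2,3-dimethylcyclohex-2-en-1-yl]oxy}dimethylsilane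
Conditions: TBSCl, imidazole, DMF, rt
Reagents that add atoms: tert-butyldimethylsilyl chloride, CC(C)(C)[Si](C)(C)Cl
Why: Standard silylation of a secondary allylic alcohol; the bulky silyl ether later directs steps 4 and 8.

Step 3
Reactants: 3 tert-butyl{[(1S)-2,3-dimethylcyclohex-2-en-1-yl]oxy}dimethylsilane
Product: 4 (4S)-4-{[tert-butyl(dimethyl)silyl]oxy}-2,3-dimethylcyclohex-2-en-1-one
Conditions: CrO3, 3,5-dimethylpyrazole, CH2Cl2, −20 °C
Reagents that add atoms: chromium trioxide, O=[Cr](=O)=O
Why: Allylic oxidation with the CrO3–3,5-dimethylpyrazole complex should convert the only unsubstituted allylic ring methylene (future C8a) into the enone carbonyl, the other allylic ring position being shielded by the silyl ether.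

Step 4
Reactants: 4 (4S)-4-{[tert-butyl(dimethyl)silyl]oxy}-2,3-dimethylcyclohex-2-en-1-one
Product: 5 (2S,3R,4S)-4-{[tert-butyl(dimethyl)silyl]oxy}-2,3-dimethylcyclohexan-1-one
Conditions: H2 (4 atm), Pd on carbon, EtOAc, rt
Reagents that add atoms: none
Why: Heterogeneous hydrogenation should add both hydrogens to the tetrasubstituted enone from the face opposite the silyl ether, which places the C5 methyl cis to the C6 oxygen; the C4a centre formed here is epimerizable and is flattened again in step 8.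

Step 5
Reactants: 5 (2S,3R,4S)-4-{[tert-butyl(dimethyl)silyl]oxy}-2,3-dimethylcyclohexan-1-one
Product: 7 (4S,5R,6S)-4-{[tert-butyl(dimethyl)silyl]oxy}-5,6-dimethylcyclohex-2-en-1-one, via trimethylsilyl enol ether 6 (not isolated)
Conditions: LiN(i-Pr)2, Me3SiCl, THF, −78 °C; then Pd(OAc)2, MeCN, rt
Reagents that add atoms: none
Why: Kinetic deprotonation should take place at the methylene (future C8) and not at the methyl-bearing methine, and the trapped silyl enol ether is dehydrosilylated by divalent palladium (Saegusa–Ito oxidation) to place the C7=C8 double bond.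

Step 6
Reactants: 7 (4S,5R,6S)-4-{[tert-butyl(dimethyl)silyl]oxy}-5,6-dimethylcyclohex-2-en-1-one; 8 diethyl {2-[methoxy(methyl)amino]-2-oxoethyl}phosphonate
Product: 9 (2E)-2-[(4S,5R,6S)-4-{[tert-butyl(dimethyl)silyl]oxy}-5,6-dimethylcyclohex-2-en-1-ylidene]-N-methoxy-N-methylacetamide
Conditions: NaH, THF, 0 °C to reflux
Reagents that add atoms: none
Why: Horner–Wadsworth–Emmons olefination of the ketone with the amide-stabilized phosphonate anion; the amide carbonyl should settle cis to the vinylic C8–H and away from the C4a methyl (E), and E/Z or deconjugated isomers are harmless because all give trienolate 13 in step 8.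

Step 7
Reactants: 9 (2E)-2-[(4S,5R,6S)-4-{[tert-butyl(dimethyl)silyl]oxy}-5,6-dimethylcyclohex-2-en-1-ylidene]-N-methoxy-N-methylacetamide; 10 vinylmagnesium bromide
Product: 11 (1E)-1-[(4S,5R,6S)-4-{[tert-butyl(dimethyl)silyl]oxy}-5,6-dimethylcyclohex-2-en-1-ylidene]but-3-en-2-one
Conditions: THF, −78 to 0 °C; inverse quench into cold 1 M HCl; used at once
Reagents that add atoms: none
Why: The N-methoxy-N-methylamide forms a stable magnesium chelate that accepts a single vinyl group and releases the vinyl ketone only on the cold acidic quench, which also keeps the freed amine from adding to the enone.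

Step 8
Reactants: 11 (1E)-1-[(4S,5R,6S)-4-{[tert-butyl(dimethyl)silyl]oxy}-5,6-dimethylcyclohex-2-en-1-ylidene]but-3-en-2-one; 12 acetone
Product: 15 (4aR,5R,6S)-6-{[tert-butyl(dimethyl)silyl]oxy}-3-(2-hydroxypropan-2-yl)-4a,5-dimethyl-4,4a,5,6-tetrahydronaphthalen-2(3H)-one (C3 epimers), via potassium trienolate 13 (not isolated), via ring-closed potassium enolate 14 (not isolated)
Conditions: KN(SiMe3)2 (1.05 equiv), THF (0.01 M), −78 to 0 °C; then ZnCl2, −78 °C; acetone, −78 to −40 °C; aq NH4Cl
Reagents that add atoms: none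
Why: Proposed new method: KN(SiMe3)2 should remove the only γ-hydrogen of the cross-conjugated trienone (C4a–H; C8 is sp2 and C3 has no removable hydrogen) to give the 3-oxidohexatriene 13 (C4a=C8a–C1=C2(O−)–C3=C4), whose thermal disrotatory 6π electrocyclization, equally a vinylogous Michael addition of the dienolate γ-carbon to the vinyl terminus, forms the C4–C4a bond. The closest known reaction types are the base-mediated cyclization of phorone to isophorone through its γ-dienolate, carbanion-accelerated triene electrocyclizations and the Michael step of the Robinson annulation; here a C=C π bond is traded for a σ bond and the regiodefined cross-conjugated enolate 14 results. Ring B closes in the six-membered endo mode (6-endo-trig), because the alternative attack through C1 would need a four-membered ring. The quaternary centre C4a is controlled by the C5 methyl and the cis C6 silyloxy group, which shield one face of the planar C4a terminus so that C4 bonds anti to them and the two methyl groups end cis; the C3 centre formed in the zinc aldol is not controlled and is erased in step 9. The step needs γ- over ε-deprotonation and an anion geometry with the vinyl group cis to C8a across C1=C2: the bulky silyl ether hinders removal of the C6 hydrogen, and the delocalized anion can rotate about C1–C2 and C1–C8a, so both olefin isomers of 11 converge. Capture of enolate 14 by acetone after transmetalation to zinc is the standard aldol of such α'-enolates.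

Step 9
Reactants: 15 (4aR,5R,6S)-6-{[tert-butyl(dimethyl)silyl]oxy}-3-(2-hydroxypropan-2-yl)-4a,5-dimethyl-4,4a,5,6-tetrahydronaphthalen-2(3H)-one
Product: 16 (4aR,5R,6S)-6-{[tert-butyl(dimethyl)silyl]oxy}-4a,5-dimethyl-3-(propan-2-ylidene)-4,4a,5,6-tetrahydronaphthalen-2(3H)-one
Conditions: MeSO2Cl, Et3N, DMAP (cat.), CH2Cl2, 0 °C; then DBU, rt
Reagents that add atoms: none
Why: Mesylation of the tertiary alcohol followed by E1cB elimination through the C3 enolate can give only the conjugated tetrasubstituted isopropylidene, and both C3 epimers converge.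

Step 10
Reactants: 16 (4aR,5R,6S)-6-{[tert-butyl(dimethyl)silyl]oxy}-4a,5-dimethyl-3-(propan-2-ylidene)-4,4a,5,6-tetrahydronaphthalen-2(3H)-one
Product: 17 (4aR,5R,6S)-6-hydroxy-4a,5-dimethyl-3-(propan-2-ylidene)-4,4a,5,6-tetrahydronaphthalen-2(3H)-one
Conditions: Bu4NF, AcOH, THF, 0 °C to rt
Reagents that add atoms: none
Why: Fluoride cleaves the silyl ether, and acetic acid buffering suppresses base-induced enolization of the dienone.

Step 11
Reactants: 18 (2S)-2-methylbutan-1-ol
Product: 19 (2S)-2-methylbutanal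
Conditions: TEMPO (cat.), PhI(OAc)2, CH2Cl2, rt; solution used directly
Reagents that add atoms: none
Why: Oxoammonium (TEMPO) oxidation under neutral conditions stops at the aldehyde and should not epimerize the α-stereocentre.

Step 12
Reactants: 19 (2S)-2-methylbutanal; 20 ethyl (2E)-4-(diethoxyphosphoryl)but-2-enoate
Product: 21 ethyl (2E,4E,6S)-6-methylocta-2,4-dienoate
Conditions: LiN(SiMe3)2, THF, −78 to 0 °C
Reagents that add atoms: none
Why: Vinylogous Horner–Wadsworth–Emmons reaction of the crotonate phosphonate anion should give the (2E,4E)-dienoate, and the low temperature protects the α-stereocentre of the aldehyde.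

Step 13
Reactants: 21 ethyl (2E,4E,6S)-6-methylocta-2,4-dienoate
Product: 22 (2E,4E,6S)-6-methylocta-2,4-dienoic acid
Conditions: LiOH, THF/H2O, rt; then 1 M HCl
Reagents that add atoms: lithium hydroxide, [Li+].[OH-]
Why: Saponification of an unhindered ethyl ester; the stereocentre is remote from any acidic position.

Step 14
Reactants: 17 (4aR,5R,6S)-6-hydroxy-4a,5-dimethyl-3-(propan-2-ylidene)-4,4a,5,6-tetrahydronaphthalen-2(3H)-one; 22 (2E,4E,6S)-6-methylocta-2,4-dienoic acid
Product: 24 (1R,2S,8aR)-1,8a-dimethyl-6-oxo-7-(propan-2-ylidene)-1,2,6,7,8,8a-hexahydronaphthalen-2-yl (2E,4E,6S)-6-methylocta-2,4-dienoate, via mixed anhydride 23 (not isolated)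
Conditions: 2,4,6-trichlorobenzoyl chloride, Et3N, THF, rt; then 17, DMAP, toluene, rt
Reagents that add atoms: none
Why: Yamaguchi esterification: the mixed anhydride should transfer the dienoyl group through DMAP to the hindered C6 alcohol with retention, since no bond to C6 is broken.

**Compound list**

1 | 2,3-dimethylcyclohex-2-en-1-one | CC1=C(C)C(=O)CCC1 | starting material
2 | (1S)-2,3-dimethylcyclohex-2-en-1-ol | CC1=C(C)[C@@H](O)CCC1 | intermediate
3 | tert-butyl{[(1S)-2,3-dimethylcyclohex-2-en-1-yl]oxy}dimethylsilane | CC1=C(C)[C@@H](O[Si](C)(C)C(C)(C)C)CCC1 | intermediate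
4 | (4S)-4-{[tert-butyl(dimethyl)silyl]oxy}-2,3-dimethylcyclohex-2-en-1-one | CC1=C(C)[C@@H](O[Si](C)(C)C(C)(C)C)CCC1=O | intermediate
5 | (2S,3R,4S)-4-{[tert-butyl(dimethyl)silyl]oxy}-2,3-dimethylcyclohexan-1-one | C[C@H]1[C@@H](C)[C@@H](O[Si](C)(C)C(C)(C)C)CCC1=O | intermediate
6 | (4S,5R,6S)-4-{[tert-butyl(dimethyl)silyl]oxy}-5,6-dimethyl-1-[(trimethylsilyl)oxy]cyclohex-1-ene | C[C@H]1[C@@H](C)[C@@H](O[Si](C)(C)C(C)(C)C)CC=C1O[Si](C)(C)C | intermediate (not isolated)
7 | (4S,5R,6S)-4-{[tert-butyl(dimethyl)silyl]oxy}-5,6-dimethylcyclohex-2-en-1-one | C[C@H]1[C@@H](C)[C@@H](O[Si](C)(C)C(C)(C)C)C=CC1=O | intermediate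
8 | diethyl {2-[methoxy(methyl)amino]-2-oxoethyl}phosphonate | CCOP(=O)(CC(=O)N(C)OC)OCC | starting material
9 | (2E)-2-[(4S,5R,6S)-4-{[tert-butyl(dimethyl)silyl]oxy}-5,6-dimethylcyclohex-2-en-1-ylidene]-N-methoxy-N-methylacetamide | C[C@H]1[C@@H](C)[C@@H](O[Si](C)(C)C(C)(C)C)C=C/C1=C\C(=O)N(C)OC | intermediate
10 | vinylmagnesium bromide | C=C[Mg]Br | starting material
11 | (1E)-1-[(4S,5R,6S)-4-{[tert-butyl(dimethyl)silyl]oxy}-5,6-dimethylcyclohex-2-en-1-ylidene]but-3-en-2-one | C[C@H]1[C@@H](C)[C@@H](O[Si](C)(C)C(C)(C)C)C=C/C1=C\C(=O)C=C | intermediate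
12 | acetone | CC(C)=O | starting material
13 | potassium (1E)-1-[(3R,4S)-4-{[tert-butyl(dimethyl)silyl]oxy}-2,3-dimethylcyclohexa-1,5-dien-1-yl]buta-1,3-dien-2-olate | [K+].[O-]/C(C=C)=C/C1=C(C)[C@@H](C)[C@@H](O[Si](C)(C)C(C)(C)C)C=C1 | intermediate (not isolated)
14 | potassium (4aR,5R,6S)-6-{[tert-butyl(dimethyl)silyl]oxy}-4a,5-dimethyl-4,4a,5,6-tetrahydronaphthalen-2-olate | CC(C)(C)[Si](C)(C)O[C@H]1C=CC2=CC([O-])=CC[C@]2(C)[C@H]1C.[K+] | intermediate (not isolated)
15 | (4aR,5R,6S)-6-{[tert-butyl(dimethyl)silyl]oxy}-3-(2-hydroxypropan-2-yl)-4a,5-dimethyl-4,4a,5,6-tetrahydronaphthalen-2(3H)-one (C3 epimers) | CC(C)(C)[Si](C)(C)O[C@H]1C=CC2=CC(=O)C(C(C)(C)O)C[C@]2(C)[C@H]1C | intermediate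
16 | (4aR,5R,6S)-6-{[tert-butyl(dimethyl)silyl]oxy}-4a,5-dimethyl-3-(propan-2-ylidene)-4,4a,5,6-tetrahydronaphthalen-2(3H)-one | CC(C)(C)[Si](C)(C)O[C@H]1C=CC2=CC(=O)C(=C(C)C)C[C@]2(C)[C@H]1C | intermediate
17 | (4aR,5R,6S)-6-hydroxy-4a,5-dimethyl-3-(propan-2-ylidene)-4,4a,5,6-tetrahydronaphthalen-2(3H)-one | O[C@H]1C=CC2=CC(=O)C(=C(C)C)C[C@]2(C)[C@H]1C | intermediate
18 | (2S)-2-methylbutan-1-ol | CC[C@H](C)CO | starting material
19 | (2S)-2-methylbutanal | CC[C@H](C)C=O | intermediate
20 | ethyl (2E)-4-(diethoxyphosphoryl)but-2-enoate | CCOC(=O)/C=C/CP(=O)(OCC)OCC | starting material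
21 | ethyl (2E,4E,6S)-6-methylocta-2,4-dienoate | CC[C@H](C)/C=C/C=C/C(=O)OCC | intermediate
22 | (2E,4E,6S)-6-methylocta-2,4-dienoic acid | CC[C@H](C)/C=C/C=C/C(=O)O | intermediate
23 | (2E,4E,6S)-6-methylocta-2,4-dienoic 2,4,6-trichlorobenzoic anhydride | CC[C@H](C)/C=C/C=C/C(=O)OC(=O)c1c(Cl)cc(Cl)cc1Cl | intermediate (not isolated)
24 | (1R,2S,8aR)-1,8a-dimethyl-6-oxo-7-(propan-2-ylidene)-1,2,6,7,8,8a-hexahydronaphthalen-2-yl (2E,4E,6S)-6-methylocta-2,4-dienoate | CC[C@H](C)/C=C/C=C/C(=O)O[C@H]1C=CC2=CC(=O)C(=C(C)C)C[C@]2(C)[C@H]1C | target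

**Count**

Total steps: 14. Longest linear sequence: 11 (steps 1–10 and 14).

**Steps most likely to fail**

Step 8 (Proposed new method). The trienolate may not close: ε-deprotonation at C6, an anion geometry that keeps C4 away from C4a, or anionic polymerization of the vinyl ketone could each divert it. The fallback makes the same C4–C4a bond intermolecularly by a Robinson annulation that sets out from enone 7. LiN(i-Pr)2 in THF at −78 °C should give the α'-enolate at C4a, which adds to 3-(trimethylsilyl)but-3-en-2-one anti to the C5 methyl to give (4S,5R,6R)-4-{[tert-butyl(dimethyl)silyl]oxy}-5,6-dimethyl-6-[3-oxo-2-(trimethylsilyl)butyl]cyclohex-2-en-1-one F1. KOH in MeOH removes silicon to give (4S,5R,6R)-4-{[tert-butyl(dimethyl)silyl]oxy}-5,6-dimethyl-6-(3-oxobutyl)cyclohex-2-en-1-one F2 and effects aldol condensation onto the enone carbonyl to give (4aR,5R,6S)-6-{[tert-butyl(dimethyl)silyl]oxy}-4a,5-dimethyl-4,4a,5,6-tetrahydronaphthalen-2(3H)-one F3. Kinetic deprotonation of F3 at C3 (LiN(i-Pr)2, then ZnCl2 and acetone, −78 °C) comes back to the route at aldol 15.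

Step 6. The phosphonate anion may enolize the hindered ketone, add in conjugate fashion at C7, or isomerize the γ-silyloxy enone on heating. The fallback brings in the two carbons by 1,2-addition and rearrangement, setting out from 7. Lithium ethoxyacetylide (ethoxyacetylene, n-BuLi, THF, −78 °C) should add to the carbonyl to give (4S,5R,6S)-4-{[tert-butyl(dimethyl)silyl]oxy}-1-(ethoxyethynyl)-5,6-dimethylcyclohex-2-en-1-ol F4. A Meyer–Schuster rearrangement (Sc(OTf)3 cat., CH2Cl2/EtOH, rt) gives ethyl (2E)-2-[(4S,5R,6S)-4-{[tert-butyl(dimethyl)silyl]oxy}-5,6-dimethylcyclohex-2-en-1-ylidene]acetate F5. Aminolysis with MeNH(OMe)·HCl and i-PrMgCl (THF, −20 °C) comes back to the route at amide 9.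

Step 3. The chromium oxidant may attack the silyloxy-bearing allylic position or the allylic methyl groups instead of the ring methylene. The fallback inverts the order of oxidation and reduction, setting out from 1. γ-Oxidation of the enone (Pd(OH)2 on carbon, t-BuOOH, K2CO3, CH2Cl2) should give 2,3-dimethylcyclohex-2-ene-1,4-dione F6. One of its two equivalent carbonyl groups is reduced with the same oxazaborolidine catalyst and a substoichiometric amount of BH3·SMe2 to (4S)-4-hydroxy-2,3-dimethylcyclohex-2-en-1-one F7. Silylation (TBSCl, imidazole, DMF) comes back to the route at 4.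

**Further compounds**

F1 | step 8 | (4S,5R,6R)-4-{[tert-butyl(dimethyl)silyl]oxy}-5,6-dimethyl-6-[3-oxo-2-(trimethylsilyl)butyl]cyclohex-2-en-1-one | CC(=O)C(C[C@]1(C)[C@@H](C)[C@@H](O[Si](C)(C)C(C)(C)C)C=CC1=O)[Si](C)(C)C
F2 | step 8 | (4S,5R,6R)-4-{[tert-butyl(dimethyl)silyl]oxy}-5,6-dimethyl-6-(3-oxobutyl)cyclohex-2-en-1-one | CC(=O)CC[C@]1(C)[C@@H](C)[C@@H](O[Si](C)(C)C(C)(C)C)C=CC1=O
F3 | step 8 | (4aR,5R,6S)-6-{[tert-butyl(dimethyl)silyl]oxy}-4a,5-dimethyl-4,4a,5,6-tetrahydronaphthalen-2(3H)-one | CC(C)(C)[Si](C)(C)O[C@H]1C=CC2=CC(=O)CC[C@]2(C)[C@H]1C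
F4 | step 6 | (4S,5R,6S)-4-{[tert-butyl(dimethyl)silyl]oxy}-1-(ethoxyethynyl)-5,6-dimethylcyclohex-2-en-1-ol | C[C@H]1[C@@H](C)[C@@H](O[Si](C)(C)C(C)(C)C)C=CC1(O)C#COCC
F5 | step 6 | ethyl (2E)-2-[(4S,5R,6S)-4-{[tert-butyl(dimethyl)silyl]oxy}-5,6-dimethylcyclohex-2-en-1-ylidene]acetate | C[C@H]1[C@@H](C)[C@@H](O[Si](C)(C)C(C)(C)C)C=C/C1=C\C(=O)OCC
F6 | step 3 | 2,3-dimethylcyclohex-2-ene-1,4-dione | CC1=C(C)C(=O)CCC1=O
F7 | step 3 | (4S)-4-hydroxy-2,3-dimethylcyclohex-2-en-1-one | CC1=C(C)[C@@H](O)CCC1=O
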